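The numbers in the tables come from a simulation from invented constants, and the scatter is random.

The number to watch in a repeat is a single fraction, and I read it below from the spring and winter runs.

| flask | substrate | free catalyst | time |
|---|---|---|---|
| spring | 0.800 M | 0.00800 M |  |
| dawn | 0.320 M | 0.00800 M |  |
| winter | 0.800 M | 0.0160 M |  |
| dusk | 2.40 M | 0.00800 M |  |
| noon | 0.800 M | 0.00800 M | 59 min |

| run | time / min | [product] / M |
|---|---|---|
| spring run | 1.6 | 0.053 |
| spring run | 3.3 | 0.115 |
| spring run | 4.9 | 0.153 |
| spring run | 6.5 | 0.210 |
| spring run | 8.2 | 0.244 |
| spring run | 9.8 | 0.283 |
| dawn run | 1.6 | 0.020 |
| dawn run | 3.3 | 0.049 |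
| dawn run | 4.9 | 0.065 |
| dawn run | 6.5 | 0.081 |
| dawn run | 8.2 | 0.097 |
| dawn run | 9.8 | 0.114 |
| winter run | 1.6 | 0.092 |
| winter run | 3.3 | 0.181 |
| winter run | 4.9 | 0.257 |
| winter run | 6.5 | 0.324 |
| winter run | 8.2 | 0.387 |
| winter run | 9.8 | 0.441 |
| dusk run | 1.6 | 0.106 |
| dusk run | 3.3 | 0.207 |
| dusk run | 4.9 | 0.309 |
| dusk run | 6.5 | 0.406 |
| dusk run | 8.2 | 0.504 |
| dusk run | 9.8 | 0.595 |

(scatter of a reading: 0.004 M)

- Overall: substrate -> product, with free catalyst as catalyst.
- Constant volume, constant temperature.
- The analysis sees a species whether free or bound.
- An order is taken over about fifteen percent of the charge, up and down.

- order of the initial rate in [substrate], near the charge of the spring run, the rate being that where two percent of its substrate are product (one fixed amount of product, the same in the runs compared)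
- order of the initial rate in [free catalyst], near the charge of the spring run, the rate being that where two percent of its substrate are product
- the dawn run starts with 0.480 M less of substrate than the spring run, and with no product. Compared where both hold the same amount of substrate, once fifteen percent of what the dawn run was charged with has turned into product, is the dawn run faster, slower or alike (within a tenth)?
- product in the noon run at 59 min, as a share of the substrate charged
- which of these the readings show (the product speeds the reaction / an uncatalysed path runs beside / the substrate pairs with itself / a little impurity takes part of the catalyst at once / the substrate kills the catalyst)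

I read each run by a pseudo-first-order constant: minus the logarithm of the fraction of substrate left, summed over its readings, divided by the sum of their times.

| Run | Constant |
|---|---|
| spring | 0.0449 min⁻¹ |
| dawn | 0.0452 min⁻¹ |
| winter | 0.0801 min⁻¹ |
| dusk | 0.0285 min⁻¹ |

The spring and winter runs start from the same 0.800 M of substrate, and the winter run has twice the free catalyst. Both pass through the same substrate levels, so their constants compare their rates. The winter constant over the spring constant is a reading of 1.78, less than 2. If the catalysed part doubles and the rest stays, that ratio is one plus the catalysed share, the part of the rate in the spring run that grows in step with the free catalyst, and this reads 0.783. The remaining 0.217 of the spring rate runs beside the catalyst, with a constant of 0.00974 min⁻¹. My reading of the order in free catalyst at the spring charge is the share itself, 0.783.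

One number is not enough, though. The dusk run has the free catalyst of the spring run and more substrate, and its constant is lower than the spring constant, so the constant moves with substrate. Held unchanged over the 59 min of the noon run, the spring constant gives 92.9 %, and that is the figure to doubt.

The forecast gives an order of 0.8 in substrate and 0.82 in free catalyst, where my reading is lower; it calls the dawn and spring runs alike at equal substrate, puts the noon run at 93 %, and says that an uncatalysed path runs beside: “It implies a catalyst-independent background”.

    free catalyst + substrate ⇌ catalyst-substrate complex, settled at all times (3.650 L mol⁻¹)
    catalyst-substrate complex + substrate ⇌ doubly bound catalyst, settled at all times (1.780 L mol⁻¹)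
    doubly bound catalyst → product + catalyst-substrate complex (6.480 min⁻¹)
    substrate → product (0.01026 min⁻¹)

The noon run reaches 90.9 %, 2.1 percentage points below the forecast. The orders come out at 0.74 in substrate and 0.76 in free catalyst, the dawn and spring runs are alike at equal substrate, and the readings show that an uncatalysed path runs beside. Carried to the dusk run, the constant beside the catalyst gives 0.0234 M min⁻¹ at its charge, against an early rate of 0.065 M min⁻¹, so the catalysed share in the dusk run is 0.642.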